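The vessel was closed, stirred and isothermal, and Z, once charged, could close to the ring G or pair into E.

| flask | Z | remark | time |
|---|---|---|---|
| summer | 5 mM | run made earlier |  |
| autumn | 20 mM | run made earlier |  |
| flask | 10 mM |  | 1.0 h |

- summer (time / min: G / %, Z / %): 0.667: 8.0, 67.5; 3.00: 15.1, 26.6; 15.0: 5.7, 0.1; 80.0: 0.2, 2.1
- autumn (time / min: G / %, Z / %): 0.667: 7.4, 40.5; 3.00: 8.2, 9.7; 15.0: 0.6, 1.7; 80.0: 0, 2.0

(each reading ± 1 percentage point)

- time up to 1.0 h at which G stands highest, in min
- the amount of G, in percent of the Z charged, at that time

- a species is counted by the Z in it: one E or Q counts as two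
- a species is counted by the Z in it: one D counts as three
- candidate steps: Z -> G; 2 Z -> E; Z + E -> D; G -> J; G <-> L; Z + G -> Q

I went through the run in slow motion. In the first instants I looked at how fast Z fell. The first Z reading of the summer run put its loss of Z at 0.589 /min around a mean 4.13 mM, and that of the autumn run at 1.36 /min around 13.2 mM. I split this loss into a first-order part, which I took to make G, and a part proportional to the concentration c of Z. The two parts stand equal at the crossover charge c*, read here as 2.81 mM. So I reckoned the share of lost Z becoming G, the selectivity, as c*/(c* + c), which I put at about 22.0% at the start of the 10 mM flask.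

In the middle of the summer run c fell, so on my split that share rose, but G was being lost as well: summer G read 15.1% at 3.00 min and 5.7% at 15.0 min. By then summer Z read 0.1%, below the scatter, and at the last summer reading G read 0.2%.

Summing the share over the fall of Z from a charge C gave my estimate of the G ever made, Y = (c*/C) ln((c* + C)/c*): 57.5% for summer, 29.4% for autumn and 42.7% for this flask. The highest G readings of the summer and autumn runs were 26.3% and 27.8% of their Y, so I took their mean and expected 11.5% at the top of this flask; I reckoned no time.

The forecast, “an interpolation, not a full fit”, gave 12.5% (10.8% to 14.5%), above my figure, at 2.5 min (1.6 min to 3.8 min).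

The flask reached its highest G, 12.0%, at 2.49 min.

    Z → G (k = 0.00298 /s)
    2 Z → E (k = 0.785 /M/s)
    Z + E → D (k = 0.0257 /M/s)
    G → J (k = 0.00280 /s)
    G ⇌ L (K = 2.79, k = 0.00201 /s)
    Z + G → Q (k = 0.298 /M/s)

That top is 28.2% of the flask's Y. I carried c* and this fraction to a neighbouring flask, the same but charged with 2.5 mM of Z. There Y came to 71.6%, which put the top at 20.2%. That flask's highest G was 20.2%.

Readings and results stem from a simulated flask with constants of no real substance; the scatter is artificial.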